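The earlier runs and the new flask stem from a simulated flask from invented constants; the scatter is artificial.

Decide first what the end state of this flask is, and carry one number towards it.

| flask | substrate | time |
|---|---|---|
| autumn | 250 mM |  |
| dusk | 150 mM |  |
| dawn | 380 mM |  |
| noon | 750 mM | 180 min |

| run | time / min | [target] / mM |
|---|---|---|
| autumn run | 22 | 5 |
| autumn run | 45 | 14 |
| autumn run | 68 | 27 |
| autumn run | 90 | 58 |
| autumn run | 110 | 81 |
| autumn run | 140 | 121 |
| autumn run | 160 | 133 |
| autumn run | 180 | 137 |
| dusk run | 22 | 1 |
| dusk run | 45 | 4 |
| dusk run | 68 | 8 |
| dusk run | 90 | 22 |
| dusk run | 110 | 34 |
| dusk run | 140 | 51 |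
| dusk run | 160 | 46 |
| dusk run | 180 | 64 |
| dawn run | 22 | 1 |
| dawn run | 45 | 25 |
| dawn run | 68 | 86 |
| dawn run | 90 | 164 |
| dawn run | 110 | 218 |
| dawn run | 140 | 240 |
| dawn run | 160 | 236 |
| dawn run | 180 | 223 |

(readings scatter by 3 mM)

- the exponent of [substrate] in the starting rate at the charge of the autumn run (at the point where two percent of the substrate have become target) (one fixed amount of target, the same in the runs compared)
- target in the noon run at 180 min, as a share of the substrate charged

- Overall: substrate -> target.
- Constant volume, constant temperature.
- An order is taken over about fifteen percent of the charge, up and down.

Two people stand at this board. Both read the sigmoidal curves as autocatalysis: target speeds its own making. The first reads the flat tops as a stall, with a high plateau at noon followed by a modest loss. The forecast is hers: order 1 and 62% of the noon charge, with the ground “This suggests the catalyst dies.”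

The second view is mine. The dawn run falls from 240 mM at 140 min to 223 mM at 180 min, so I take a flask heading towards no target, with the top marking a balance of making and losing. Then the dawn run gives a budget. It is missing 157 mM of its charge at 180 min, and the area under its target curve, spread over those 180 min, is a mean [target] of 135 mM. The loss constant, a first-order constant defined as missing charge per unit of that area, is 0.00644 min⁻¹. It is a ceiling, since any unreacted charge is booked as lost. Starting from the forecast's peak of 75% near 110 min, it leaves 47.8% at 180 min, less than the forecast's share.

The flask gives order 0.85 and 52.6%, which is 9.4 percentage points below the forecast and 4.8 points above my figure. The first view keeps a region: in the dawn run from 140 min to 160 min the readings differ by 4.00 mM, close to the scatter of 3 mM, so a plateau describes that stretch fairly.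

    substrate ⇌ intermediate (0.004566 min⁻¹, 0.007560 min⁻¹)
    intermediate → target (0.007560 min⁻¹)
    substrate + target → 2 target (0.1704 L mol⁻¹ min⁻¹)
    target → decomposed product (0.005172 min⁻¹)

Noon shows the reason: with the step from target to decomposed product removed, it gives 97.5% at 180 min instead of 52.6%, and that step accounts for 95% of what is missing. In the autumn run at 180 min, the same constant books 73.0 mM as lost, out of 113 mM missing.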